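Ring numbering: C1 (C=O), C2=C3, C4 (OMe), C5 (CH2), C6 (quaternary); side chain C7 (CHCH3), C8 (ArCHOH). The plan rests on the row C8–C7–C6–C1, a γ-hydroxy ketone whose quaternary α-carbon C6 belongs to the six-membered ring. This pattern is what a Prins addition ended by a pinacol shift leaves behind.
Late stage: C8–OH comes from its TES ether, C4–OMe from C4–OH, and the C2=C3/C4–O array from the C3=C4 alkene of a cyclohex-4-enone by way of its epoxide.
Key disconnection: C7–C8 and C5–C6 are cut together, which takes the cyclohexenone back to 3,4,5-trimethoxybenzaldehyde and an achiral 1-[(Z)-alkenyl]cyclopent-3-enol TES ether.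
Precursor: C6–allyl and C7–CH3 come from alkoxide-directed anti allylmagnesiation/methylation of 1-ethynylcyclopent-3-enol, which is made from cyclopent-3-enone.
Ring order: the arene and the cyclopentene are bought; the only ring made is the cyclohexenone, formed in step 5 by one-carbon enlargement of the cyclopentene.

Key step: step 5

Assumption: the sense of induction of the confined acid cannot be derived from first principles, so a trial run settles the choice between its two enantiomers, each made the same way from the corresponding BINOL.

Step 1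
Reactants: 1 cyclopent-3-en-1-ol
Product: 2 cyclopent-3-en-1-one
Conditions: Dess–Martin periodinane (1.2 equiv), CH2Cl2, 0 °C → rt
Reagents that add atoms: none
Why: Dess–Martin oxidation of a secondary alcohol runs under nearly neutral conditions, so the β,γ-alkene should stay out of conjugation, and no stereocentre is involved.

Step 2
Reactants: 2 cyclopent-3-en-1-one; 3 ethynylmagnesium bromide
Product: 4 1-ethynylcyclopent-3-en-1-ol
Conditions: 3 (1.3 equiv), LaCl3·2LiCl (1 equiv), THF, −78 → 0 °C; aq. work-up
Reagents that add atoms: none
Why: 1,2-Addition of an alkynyl Grignard reagent to a ketone, with the lanthanum salt raising carbonyl electrophilicity so that addition outruns enolisation of the doubly activated α-methylenes, gives a carbinol carbon that bears two identical ring arms and is therefore not a stereocentre.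

Step 3
Reactants: 4 1-ethynylcyclopent-3-en-1-ol; 5 allylmagnesium bromide
Product: 7 1-[(2Z)-hexa-2,5-dien-3-yl]cyclopent-3-en-1-ol, via oxamagnesacyclopentene chelate 6 (not isolated)
Conditions: 5 (3.5 equiv), CuI (10 mol%), Et2O, −10 °C → rt; then MeI (6 equiv), THF, 0 °C → rt; aq. work-up
Reagents that add atoms: iodomethane, CI
Why: Alkoxide-directed anti carbomagnesiation of a propargylic alcohol places the allyl group on the proximal carbon C6 and magnesium on C7 cis to the carbinol carbon inside the five-membered chelate 6, and copper-catalysed methylation of the alkenyl–magnesium bond proceeds with retention, so that CH3 ends cis to C1 and trans to allyl (Z).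

Step 4
Reactants: 7 1-[(2Z)-hexa-2,5-dien-3-yl]cyclopent-3-en-1-ol
Product: 8 triethyl({1-[(2Z)-hexa-2,5-dien-3-yl]cyclopent-3-en-1-yl}oxy)silane
Conditions: TESOTf (1.3 equiv), 2,6-lutidine (2 equiv), CH2Cl2, −78 → 0 °C
Reagents that add atoms: triethylsilyl trifluoromethanesulfonate, CC[Si](CC)(CC)OS(=O)(=O)C(F)(F)F
Why: Silylation of a hindered tertiary alcohol by a silyl triflate in the presence of a hindered pyridine base is fast even at low temperature, where the tertiary allylic C–O bond does not ionise and the Z alkene is not disturbed.

Step 5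
Reactants: 8 triethyl({1-[(2Z)-hexa-2,5-dien-3-yl]cyclopent-3-en-1-yl}oxy)silane; 9 3,4,5-trimethoxybenzaldehyde
Product: 11 (2R)-2-allyl-2-[(1S,2S)-1-(triethylsilyloxy)-1-(3,4,5-trimethoxyphenyl)propan-2-yl]cyclohex-4-en-1-one, via silyloxocarbenium ion 10 (not isolated)
Conditions: 9 (2 equiv), IDPi acid [(3,3'-Ar2-1,1'-binaphthalene-2,2'-diolato)P(=NSO2CF3)]2NH with Ar = 3,5-(CF3)2C6H3 (5 mol%, the enantiomer that delivers 11), 4 Å MS, toluene–CH2Cl2, −60 °C
Reagents that add atoms: none
Why: Proposed new method: the confined chiral acid hydrogen-bonds and protonates aldehyde 9, C7 of the trisubstituted alkene of 8 attacks the carbonyl carbon (C7–C8 bond), and while charge builds at C6 the ring methylene that lies antiperiplanar to the new bond shifts from C1 to C6 (C5–C6 bond) to give ion 10, whose silyl group is handed within the ion pair from the C1 oxygen to the nearby C8 hydroxyl, which frees the ketone and returns the proton to the catalyst. The closest known reaction types are the racemic Prins–pinacol ring enlargement of 1-alkenylcycloalkanol silyl ethers by aldehydes or acetals under SnCl4 or related Lewis acids and the enantioselective addition of unactivated dienes and alkenes to aromatic aldehydes under imidodiphosphorimidate acids, but their union in an enantioselective intermolecular form has not been shown. The six-membered ring is closed by ring enlargement, a 1,2-alkyl shift that inserts C6 between C1 and C5 of the cyclopentene, and since the two ring methylenes of achiral 8 are enantiotopic the choice between them is a facial and not a regiochemical one. C6 and C7 are linked by the Z geometry of 8 together with anti addition across the alkene (C8 to one face of C7 and C5 to the opposite face of C6), which translates attack through the Si face of C7 into 6R,7S. C8 (S) is set by the catalyst anion, which must expose the Si face of the aldehyde, and the anti C7/C8 relation by a synclinal open transition state in which the aryl group points away from the fully substituted C6, the formyl hydrogen lies over the crowded CH3/C1 flank of the Z alkene and the small O–H···anion unit lies over the open H/allyl flank next to the growing positive charge, an arrangement for which a proton is chosen as activator because a bulky metal or silyl group on oxygen would push the system to the antiperiplanar, syn-selective mode. The step needs site selectivity for the trisubstituted alkene over the terminal and ring alkenes, secured by its higher nucleophilicity and by the silyloxy carbon next to C6 that ends the cation at once, and it needs the aldehyde to win over the bare proton as electrophile and the tertiary allylic silyl ether to resist ionisation, for which excess 9, low temperature and a weakly polar solvent are used.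

Step 6
Reactants: 11 (2R)-2-allyl-2-[(1S,2S)-1-(triethylsilyloxy)-1-(3,4,5-trimethoxyphenyl)propan-2-yl]cyclohex-4-en-1-one
Product: 12 (1S,4R,6R)-4-allyl-4-[(1S,2S)-1-(triethylsilyloxy)-1-(3,4,5-trimethoxyphenyl)propan-2-yl]-7-oxabicyclo[4.1.0]heptan-3-one (epoxide oxygen cis to the C7 chain and trans to allyl)
Conditions: mCPBA (1.05 equiv), CH2Cl2, 0 °C
Reagents that add atoms: 3-chloroperoxybenzoic acid, OOC(=O)c1cccc(Cl)c1
Why: Prilezhaev epoxidation is expected to pick the cis-disubstituted ring alkene over the less electron-rich terminal allyl group, and in the half-chair that keeps the branched C7 chain equatorial and the allyl group axial on C6 the peracid should approach C3=C4 from the face opposite the allyl group, cis to the C7 chain, which sets C4 as R (and the transient C3 centre).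

Step 7
Reactants: 12 (1S,4R,6R)-4-allyl-4-[(1S,2S)-1-(triethylsilyloxy)-1-(3,4,5-trimethoxyphenyl)propan-2-yl]-7-oxabicyclo[4.1.0]heptan-3-one
Product: 13 (4R,6R)-6-allyl-4-hydroxy-6-[(1S,2S)-1-(triethylsilyloxy)-1-(3,4,5-trimethoxyphenyl)propan-2-yl]cyclohex-2-en-1-one
Conditions: DBU (0.2 equiv), CH2Cl2, 0 °C
Reagents that add atoms: none
Why: Base-induced E1cB isomerisation of a β,γ-epoxy ketone to a γ-hydroxy enone: only C2 can be deprotonated because C6 is quaternary, the enolate expels the C3–O bond, and the C4–O bond and its configuration are not touched.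

Step 8
Reactants: 13 (4R,6R)-6-allyl-4-hydroxy-6-[(1S,2S)-1-(triethylsilyloxy)-1-(3,4,5-trimethoxyphenyl)propan-2-yl]cyclohex-2-en-1-one
Product: 14 (4R,6R)-6-allyl-4-methoxy-6-[(1S,2S)-1-(triethylsilyloxy)-1-(3,4,5-trimethoxyphenyl)propan-2-yl]cyclohex-2-en-1-one
Conditions: MeI (10 equiv), Ag2O (3 equiv), 4 Å MS, CH2Cl2, rt, dark
Reagents that add atoms: iodomethane, CI
Why: Purdie methylation (MeI/Ag2O) alkylates the secondary allylic alcohol without a free alkoxide or dienolate, so C4 is not epimerised through γ-deprotonation and the TES ether, enone and allyl group are left alone.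

Step 9
Reactants: 14 (4R,6R)-6-allyl-4-methoxy-6-[(1S,2S)-1-(triethylsilyloxy)-1-(3,4,5-trimethoxyphenyl)propan-2-yl]cyclohex-2-en-1-one
Product: 15 (4R,6R)-6-allyl-6-[(1S,2S)-1-hydroxy-1-(3,4,5-trimethoxyphenyl)propan-2-yl]-4-methoxycyclohex-2-en-1-one
Conditions: HF·pyridine, pyridine, THF, 0 °C
Reagents that add atoms: none
Why: Fluoride-driven cleavage of the Si–O bond under buffered, weakly acidic conditions frees the benzylic C8 alcohol without ionising it and without touching the γ-methoxy enone, so all four stereocentres are carried unchanged into 15.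

Compound list
1 | cyclopent-3-en-1-ol | OC1CC=CC1 | starting material
2 | cyclopent-3-en-1-one | O=C1CC=CC1 | intermediate
3 | ethynylmagnesium bromide | C#C[Mg]Br | starting material
4 | 1-ethynylcyclopent-3-en-1-ol | C#CC1(O)CC=CC1 | intermediate
5 | allylmagnesium bromide | C=CC[Mg]Br | starting material
6 | 4-allyl-1-oxa-2-magnesaspiro[4.4]nona-3,7-diene (chelate, not isolated) | C=CCC1=C[Mg]OC12CC=CC2 | intermediate
7 | 1-[(2Z)-hexa-2,5-dien-3-yl]cyclopent-3-en-1-ol | C=CC/C(=C/C)C1(O)CC=CC1 | intermediate
8 | triethyl({1-[(2Z)-hexa-2,5-dien-3-yl]cyclopent-3-en-1-yl}oxy)silane | C=CC/C(=C/C)C1(O[Si](CC)(CC)CC)CC=CC1 | intermediate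
9 | 3,4,5-trimethoxybenzaldehyde | COc1cc(C=O)cc(OC)c1OC | starting material
10 | ring-enlarged O-triethylsilyl oxocarbenium ion with free C8 hydroxyl (ion pair with the catalyst anion, not isolated) | C=CC[C@]1([C@H](C)[C@H](O)c2cc(OC)c(OC)c(OC)c2)CC=CCC1=[O+][Si](CC)(CC)CC | intermediate
11 | (2R)-2-allyl-2-[(1S,2S)-1-(triethylsilyloxy)-1-(3,4,5-trimethoxyphenyl)propan-2-yl]cyclohex-4-en-1-one | C=CC[C@]1([C@H](C)[C@H](O[Si](CC)(CC)CC)c2cc(OC)c(OC)c(OC)c2)CC=CCC1=O | intermediate
12 | (1S,4R,6R)-4-allyl-4-[(1S,2S)-1-(triethylsilyloxy)-1-(3,4,5-trimethoxyphenyl)propan-2-yl]-7-oxabicyclo[4.1.0]heptan-3-one | C=CC[C@]1([C@H](C)[C@H](O[Si](CC)(CC)CC)c2cc(OC)c(OC)c(OC)c2)C[C@H]3O[C@H]3CC1=O | intermediate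
13 | (4R,6R)-6-allyl-4-hydroxy-6-[(1S,2S)-1-(triethylsilyloxy)-1-(3,4,5-trimethoxyphenyl)propan-2-yl]cyclohex-2-en-1-one | C=CC[C@]1([C@H](C)[C@H](O[Si](CC)(CC)CC)c2cc(OC)c(OC)c(OC)c2)C[C@@H](O)C=CC1=O | intermediate
14 | (4R,6R)-6-allyl-4-methoxy-6-[(1S,2S)-1-(triethylsilyloxy)-1-(3,4,5-trimethoxyphenyl)propan-2-yl]cyclohex-2-en-1-one | C=CC[C@]1([C@H](C)[C@H](O[Si](CC)(CC)CC)c2cc(OC)c(OC)c(OC)c2)C[C@@H](OC)C=CC1=O | intermediate
15 | (4R,6R)-6-allyl-6-[(1S,2S)-1-hydroxy-1-(3,4,5-trimethoxyphenyl)propan-2-yl]-4-methoxycyclohex-2-en-1-one | C=CC[C@]1([C@H](C)[C@H](O)c2cc(OC)c(OC)c(OC)c2)C[C@@H](OC)C=CC1=O | target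

Total step count: 9. Longest linear sequence: 9 steps (1 → 15).

Steps most likely to fail

**1. Step 5.**
- Protonation of the alkene (a proton-initiated semipinacol shift) or ionisation of the tertiary allylic C–O bond may outrun aldehyde addition.
- The bulky nucleophile may fit the catalyst pocket badly, with loss of rate and of enantioselectivity.
- A silylium-carried background cycle, or drift to the antiperiplanar transition state, may erode the C7/C8 relation.
- Capture of ion 10 at carbon instead of at silicon may stall the silyl relay.
- Alkoxide-rich titanium BINOLates are judged too weak to activate this electron-rich aldehyde toward an unactivated alkene, which is why a strong confined acid is chosen.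

**2. Step 6.**
- Facial selectivity may be poor, because the half-chair with allyl axial and the half-chair with the C7 chain axial may lie close in energy.
- Some epoxidation of the allyl group may compete.

Fallback, from 11 back to 13. Selectivity is no longer asked of the epoxidation. The mixture of 12 and its face isomer, the (1R,4R,6S)-epoxide F1, is opened with DBU as in step 7, and the C4 epimers are separated as alcohols. The (4S)-alcohol F2 is inverted by a Mitsunobu reaction (4-nitrobenzoic acid, PPh3, DIAD, toluene, 0 °C) to the (4R)-4-nitrobenzoate F3. Brief methanolysis (K2CO3, MeOH, 0 °C) gives 13, so both epoxides converge on the same alcohol.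

**3. Step 3.**
- Deprotonation of the terminal alkyne may compete with carbometalation.
- Addition next to the fully substituted carbinol carbon may be slow.
- The alkenyl–magnesium bond may be protonated by unreacted alkyne before it is methylated.

Fallback, from 2 back to 7. The alkene geometry is fixed before the C1–C6 bond is made. But-3-enyltriphenylphosphonium bromide is converted (n-BuLi; I2; NaHMDS, THF, −78 to −20 °C) into its α-iodo ylide and condensed with acetaldehyde in a Stork–Zhao-type iodo-olefination. This should give (Z)-4-iodohexa-1,4-diene F4. Iodine–lithium exchange (t-BuLi, 2 equiv, Et2O, −78 °C) gives with retention (2E)-hexa-2,5-dien-3-yllithium F5 (methyl cis to lithium). After transmetalation with CeCl3 this adds to ketone 2 at −78 °C to give 7.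

Further compounds
F1 | step 6 | (1R,4R,6S)-4-allyl-4-[(1S,2S)-1-(triethylsilyloxy)-1-(3,4,5-trimethoxyphenyl)propan-2-yl]-7-oxabicyclo[4.1.0]heptan-3-one | C=CC[C@]1([C@H](C)[C@H](O[Si](CC)(CC)CC)c2cc(OC)c(OC)c(OC)c2)C[C@@H]3O[C@@H]3CC1=O
F2 | step 6 | (4S,6R)-6-allyl-4-hydroxy-6-[(1S,2S)-1-(triethylsilyloxy)-1-(3,4,5-trimethoxyphenyl)propan-2-yl]cyclohex-2-en-1-one | C=CC[C@]1([C@H](C)[C@H](O[Si](CC)(CC)CC)c2cc(OC)c(OC)c(OC)c2)C[C@H](O)C=CC1=O
F3 | step 6 | (1R,5R)-5-allyl-4-oxo-5-[(1S,2S)-1-(triethylsilyloxy)-1-(3,4,5-trimethoxyphenyl)propan-2-yl]cyclohex-2-en-1-yl 4-nitrobenzoate | C=CC[C@]1([C@H](C)[C@H](O[Si](CC)(CC)CC)c2cc(OC)c(OC)c(OC)c2)C[C@@H](OC(=O)c3ccc(cc3)[N+](=O)[O-])C=CC1=O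
F4 | step 3 | (Z)-4-iodohexa-1,4-diene | C=CC/C(I)=C/C
F5 | step 3 | (2E)-hexa-2,5-dien-3-yllithium (methyl cis to lithium) | C=CC/C([Li])=C/C
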